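The earlier runs and the new flask were computed from invented constants, noise included.

Per minute, what share of the E still in the flask turns into D? Call that the clearing rate k′, the pseudo-first-order constant: the natural log of E charged over E remaining, divided by the time.

in all of them: Z 200 mM (held)
- summer: E 0.75 M; run made earlier
- dawn: E 3 M; run made earlier
- flask: E 1.5 M; time 8.0 min

| summer: time / min | summer: D / % | dawn: time / min | dawn: D / % |
|---|---|---|---|
| 0.417 | 6 | 0.417 | 5 |
| 1.33 | 29 | 1.33 | 18 |
| 2.50 | 42 | 2.50 | 34 |
| 4.00 | 62 | 4.00 | 49 |
| 5.00 | 64 | 5.00 | 56 |
| 6.00 | 73 | 6.00 | 68 |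

(readings scatter by 2 percentage points)

* D at 8.0 min, in percent of the E charged
* the change that raises the amount of D at 8.0 min, in percent of the E charged most ("none" if none brings more than 2 percentage points) (gamma / delta / none)
* amount of D at 8.0 min, in percent of the E charged, after delta

- gamma: doubling the transfer coefficient of Z, all else as stated
- delta: doubling the saturation concentration of Z, all else as stated

The last readings give k′ = 0.218 min⁻¹ for summer and 0.190 min⁻¹ for dawn, each with the scatter of its reading. Two chemists read this pair differently.

The first holds that J stands near a steady level, so E simply decays. The dawn charge is 4.00 times the summer charge, yet k′ is lower by a factor of only 1.15. The flask's charge of 1.5 M lies at the geometric middle of the two, so she takes the flask's clearing rate as their geometric mean, 0.204 min⁻¹.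

The second holds that gas supply caps the D made per minute. Dawn averaged 0.340 M min⁻¹ over 6.00 min. At that ceiling the flask's E lasts 4.41 min, less than 8.0 min, so he expects 100 percent and no useful change.

My own reckoning follows the first. With k′ held, the E remaining decays exponentially, and D reaches 80.4%. If J keeps its share of saturation, delta doubles k′ and gives 96.2%.

The forecast, by a fit of its own, comes down on her side: 80%, delta, 95%. In its words: “The modest slowing at high E shows partial gas-transfer limitation.”

The flask gives 82.5%, and the best change is delta, which brings 95.4%.

    J → X (k = 0.00450 s⁻¹)
    E + J → D (k = 0.0340 L mol⁻¹ s⁻¹)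
    Z ⇌ J, rate k3*(csat - [J]) (kL = 0.0750 s⁻¹)
    2 J → Q (k = 0.160 L mol⁻¹ s⁻¹)

Read back, the flask's k′ is 0.218 min⁻¹, and the constant of E + J → D times J at 4.00 min is 0.222 min⁻¹. Carried to the same flask read at 15 min, the estimate 0.204 min⁻¹ gives 95.3%; that flask stands at 96.9%. The second chemist's ground lies toward heavier charges: with E raised to 2.97 M the flask's answer has moved 5 points, and in the flask gamma gains 6.6 percentage points, half of delta's gain. In the flask, from 0.800 min to 8.00 min, transfer of Z fed J while E + J → D, 2 J → Q and J → X ran, and J went from 0.0964 M to 0.119 M. There D stood at 55.5% at 4.00 min, and E stood at 17.5% at 8.00 min.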